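**Retrosynthetic overview**
1. Final operation: one acid treatment removes every protecting group (tert-butyl ester, two MOM ethers, 7-O-SiEt3) from the assembled bicycle.
2. Key disconnection: C8a–C4a and O2–C3 are cut together. This unfolds carbocycle and pyran into an isomeric acyclic β-aroyloxy aldehyde / conjugated diynone.
3. C5–C6: a lithium ene-diynide adds to the lactone-type carbonyl of a dioxolanone, so the lactic acid carboxyl carbon becomes C6.
4. C7–C8: an aldol of the L-lactic acid/pivalaldehyde dioxolanone enolate with 3,3-diethoxypropanal sets both stereocentres. O8 is then acylated with protected orsellinoyl chloride (arene ring bought).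
5. Ring order: temporary dioxolanone (made first, destroyed in the alkynylation), then carbocycle, then pyran, the last two in one flask.

Assumption: the SMILES defines the target as the (7R,8R) isomer with 7-OH and 8-O-acyl cis, and the (+) sign is taken to belong to it. Atom labels (C1, O2, C3 … C8a) follow the isochromene numbering of the target throughout.

**Step 1**
Reactants: 1 L-(+)-lactic acid [(S)-2-hydroxypropanoic acid]; 2 pivalaldehyde
Product: 3 (2S,5S)-2-tert-butyl-5-methyl-1,3-dioxolan-4-one (cis)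
Conditions: p-MeC6H4SO3H·H2O (cat.), H2SO4 (cat.), pentane, reflux, Dean–Stark; recrystallise, pentane/Et2O, −78 °C
Reagents that add atoms: none
Why: Acid-catalysed acetalisation with azeotropic water removal, in which C5 keeps the lactic acid configuration and the new acetal centre C2 equilibrates to the favoured cis isomer (about 4:1), obtained pure by cold crystallisation.

**Step 2**
Reactants: 4 ethyl 3,3-diethoxypropanoate
Product: 5 3,3-diethoxypropanal
Conditions: (Me2CHCH2)2AlH (1.05 equiv), CH2Cl2, −78 °C; then H2O, −78 °C → rt, filter through Celite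
Reagents that add atoms: none
Why: Partial ester reduction, since the aluminium hemiacetal is stable at −78 °C and releases the aldehyde only on quench, while the acetal is inert to hydride.

**Step 3**
Reactants: 3 (2S,5S)-2-tert-butyl-5-methyl-1,3-dioxolan-4-one; 5 3,3-diethoxypropanal
Product: 7 (2S,5R)-2-tert-butyl-5-[(1R)-3,3-diethoxy-1-hydroxypropyl]-5-methyl-1,3-dioxolan-4-one, via lithium enolate 6 (not isolated)
Conditions: LiN(CHMe2)2 (1.05 equiv), THF, −78 °C, 30 min; 5 (1.2 equiv), −78 °C, 1 h; AcOH, −78 °C; SiO2 chromatography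
Reagents that add atoms: none
Why: Aldol addition with self-regeneration of the stereocentre, where the tert-butyl group shields one face of planar 6 so that bond formation anti to it fixes C7 as R (net retention), and the closed Zimmerman–Traxler chair of this ring enolate (methyl cis to OLi, aldehyde chain equatorial) puts methyl and 8-OH syn, i.e. O7/O8 anti in the zigzag = (8R), expected about 4:1 with the minor epimer removed by chromatography.

**Step 4**
Reactants: 8 orsellinic acid (2,4-dihydroxy-6-methylbenzoic acid)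
Product: 10 2,4-bis(methoxymethoxy)-6-methylbenzoic acid, via methoxymethyl ester 9 (not isolated)
Conditions: NaH (3.3 equiv), MeOCH2Cl (3.3 equiv), DMF, 0 °C → rt; then LiOH, THF/H2O, rt; 1 M HCl to pH 4, 0 °C
Reagents that add atoms: chloromethyl methyl ether COCCl
Why: Williamson-type O-alkylation of all three acidic sites followed by selective cleavage of the acyloxymethyl ether, which hydroxide attacks at the unhindered O–CH2–O carbon although the di-ortho-substituted carbonyl is shielded, the aryl MOM ethers being base-stable.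

**Step 5**
Reactants: 10 2,4-bis(methoxymethoxy)-6-methylbenzoic acid; 7 aldol adduct
Product: 12 (1R)-1-[(2S,4R)-2-tert-butyl-4-methyl-5-oxo-1,3-dioxolan-4-yl]-3,3-diethoxypropyl 2,4-bis(methoxymethoxy)-6-methylbenzoate, via acid chloride 11 (not isolated)
Conditions: 10, Me2C=C(Cl)NMe2 (1.1 equiv), CH2Cl2, 0 °C → rt; then 7, Et3N (2 equiv), 4-(dimethylamino)pyridine (0.5 equiv), rt → 40 °C
Reagents that add atoms: none
Why: Esterification by acylpyridinium (nucleophilic) catalysis, in which the α-chloroenamine makes the acid chloride without HCl so that MOM ethers and acetal survive, the electron-rich di-ortho-substituted aroyl chloride transfers its acyl group as mesitoyl chloride does, and no bond at C8 is broken so (8R) is retained.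

**Step 6**
Reactants: 13 1,4-bis(trimethylsilyl)buta-1,3-diyne
Product: 15 5-(trimethylsilyl)penta-2,4-diynal, via lithium silylbutadiynide 14 (not isolated)
Conditions: MeLi·LiBr (1.0 equiv), THF, −78 °C → rt; DMF (1.5 equiv), −78 → 0 °C; AcOH (2.2 equiv), −78 °C
Reagents that add atoms: N,N-dimethylformamide CN(C)C=O
Why: Selective single Si–C cleavage by methyllithium gives the monolithio diyne, which DMF formylates, and the acidic quench keeps the liberated dimethylamine from adding to the ynal.

**Step 7**
Reactants: 15 5-(trimethylsilyl)penta-2,4-diynal; 16 tert-butyl 2-(diethoxyphosphoryl)acetate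
Product: 18 tert-butyl (2E)-7-(trimethylsilyl)hept-2-ene-4,6-diynoate, via sodium phosphonate carbanion 17 (not isolated)
Conditions: 16, NaH (1.05 equiv), THF, 0 °C; 15, −78 → 0 °C
Reagents that add atoms: none
Why: Horner–Wadsworth–Emmons olefination, in which reversible addition of the stabilised phosphonate anion delivers the E-enoate (expected above 10:1).

**Step 8**
Reactants: 18 tert-butyl (2E)-7-(trimethylsilyl)hept-2-ene-4,6-diynoate
Product: 19 tert-butyl (2E)-hept-2-ene-4,6-diynoate
Conditions: K2CO3 (0.1 equiv), MeOH/THF, 0 °C, 20 min; kept as a cold THF solution and used at once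
Reagents that add atoms: none
Why: Base-catalysed protodesilylation of an alkynylsilane, where methoxide attacks silicon, the tert-butyl ester is untouched, and the short cold reaction avoids conjugate addition of methanol.

**Step 9**
Reactants: 19 tert-butyl (2E)-hept-2-ene-4,6-diynoate; 12 dioxolanone aryl ester
Product: 22 tert-butyl (2E,9R,10R)-10-{[2,4-bis(methoxymethoxy)-6-methylbenzoyl]oxy}-12,12-diethoxy-9-hydroxy-9-methyl-8-oxododec-2-ene-4,6-diynoate, via lithium enediynide 20 (not isolated), via lithium hemiketal alkoxide 21 (not isolated)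
Conditions: 19 (1.4 equiv), LiN(SiMe3)2 (1.3 equiv), THF, −78 °C; 12, −78 → −40 °C; AcOH, −78 °C; SiO2
Reagents that add atoms: none
Why: 1,2-Addition of an alkynyllithium to a lactone-type carbonyl, in which alkoxide 21 persists in the cold so no second addition occurs, protonation collapses it to the ynone with loss of pivalaldehyde and release of 7-OH, the di-ortho-substituted aryl ester and the tert-butyl ester are too hindered to compete, and the quaternary C7 and C8 cannot epimerise.

**Step 10**
Reactants: 22 α′-hydroxy diynone acetal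
Product: 24 tert-butyl (2E,9R,10R)-10-{[2,4-bis(methoxymethoxy)-6-methylbenzoyl]oxy}-9-methyl-8,12-dioxo-9-[(triethylsilyl)oxy]dodec-2-ene-4,6-diynoate, via collidinium salt 23 (not isolated)
Conditions: Et3SiOSO2CF3 (2.5 equiv), 2,4,6-trimethylpyridine (4 equiv), CH2Cl2, 0 °C, 1 h; then H2O, 0 °C → rt
Reagents that add atoms: triethylsilyl trifluoromethanesulfonate CC[Si](CC)(CC)OS(=O)(=O)C(F)(F)F; water O
Why: Silyl triflate/hindered pyridine chemistry does two jobs at once, silylating the tertiary alcohol and turning the dialkyl acetal (which ionises faster than the aryl MOM ethers or the conjugated tert-butyl ester) into the α-alkoxy pyridinium salt 23, which water hydrolyses to the aldehyde in a medium never basic enough for E1cB loss of the aroyloxy group.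

**Step 11 (key step)**
Reactants: 24 acyclic aldehyde–diynone
Product: 27 tert-butyl (2E)-3-[(7R,8R)-8-{[2,4-bis(methoxymethoxy)-6-methylbenzoyl]oxy}-7-methyl-6-oxo-7-[(triethylsilyl)oxy]-7,8-dihydro-6H-isochromen-3-yl]prop-2-enoate, via formyl enynone 25 (not isolated), via hydroxymethylene dienone 26 (not isolated)
Conditions: [(t-Bu)2(2-PhC6H4)P]AuCl (5 mol %), AgOP(O)(OPh)2 (5 mol %), (PhO)2P(O)OH (15 mol %), 4 Å molecular sieves, ClCH2CH2Cl (0.01 M), 40 °C
Reagents that add atoms: none
Why: Proposed new method: a double 6-endo-dig cycloisomerisation under a monovalent gold phosphate in which the aldehyde serves as a C,O-bisnucleophile toward the two alkynes of the diynone – the phosphate shuttles a proton to give the neutral enol (never a free enolate, so E1cB loss of the C8 aroyloxy group is not opened), C8a adds to the gold-bound ynone at its Michael-polarised β-carbon C4a (5-exo attack at C5 is electronically mismatched, larger rings are out of reach, and the 7-O-SiEt3 group blocks 5-endo-dig furanone closure), protodeauration gives 25, its doubly activated C8a–H tautomerises to 26, and the enol oxygen adds to gold-activated C3 (δ-carbon of the enynone) to close the pyran, the whole being a strongly exergonic isomerisation that leaves C7 and C8 untouched and keeps no new stereocentre; the closest known reaction types are the gold-catalysed Conia-ene and enol ether–alkyne carbocyclisations, phosphoric-acid enol catalysis of Michael additions, and the gold-catalysed 6-endo cycloisomerisation of 2-alkynylbenzaldehydes.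

**Step 12**
Reactants: 27 protected bicycle
Product: 28 (+)-(2E)-3-[(7R,8R)-8-[(2,4-dihydroxy-6-methylbenzoyl)oxy]-7-hydroxy-7-methyl-6-oxo-7,8-dihydro-6H-isochromen-3-yl]prop-2-enoic acid
Conditions: CF3CO2H/CH2Cl2/H2O (10:10:1), 0 °C → rt
Reagents that add atoms: none
Why: Global acidolysis (tert-butyl ester by loss of isobutene, MOM ethers by acetal hydrolysis, silyl ether by protodesilylation), in which the core is reversibly protonated at O6 to a hydroxypyrylium that disfavours ionisation at C8, the hindered aryl ester resists hydrolysis, and neither stereocentre is touched.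

**Compound list**
1 | L-(+)-lactic acid, (S)-2-hydroxypropanoic acid | C[C@H](O)C(=O)O | starting material
2 | pivalaldehyde (2,2-dimethylpropanal) | CC(C)(C)C=O | starting material
3 | (2S,5S)-2-tert-butyl-5-methyl-1,3-dioxolan-4-one | C[C@@H]1O[C@H](C(C)(C)C)OC1=O | intermediate
4 | ethyl 3,3-diethoxypropanoate | CCOC(=O)CC(OCC)OCC | starting material
5 | 3,3-diethoxypropanal | O=CCC(OCC)OCC | intermediate
6 | lithium (2S)-2-tert-butyl-5-methyl-1,3-dioxol-4-olate, enolate of 3 (not isolated) | CC1=C([O-])O[C@@H](C(C)(C)C)O1.[Li+] | intermediate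
7 | (2S,5R)-2-tert-butyl-5-[(1R)-3,3-diethoxy-1-hydroxypropyl]-5-methyl-1,3-dioxolan-4-one | C[C@]1([C@H](O)CC(OCC)OCC)O[C@H](C(C)(C)C)OC1=O | intermediate
8 | orsellinic acid (2,4-dihydroxy-6-methylbenzoic acid) | Cc1cc(O)cc(O)c1C(=O)O | starting material
9 | methoxymethyl 2,4-bis(methoxymethoxy)-6-methylbenzoate (not isolated) | Cc1cc(OCOC)cc(OCOC)c1C(=O)OCOC | intermediate
10 | 2,4-bis(methoxymethoxy)-6-methylbenzoic acid | Cc1cc(OCOC)cc(OCOC)c1C(=O)O | intermediate
11 | 2,4-bis(methoxymethoxy)-6-methylbenzoyl chloride (not isolated) | Cc1cc(OCOC)cc(OCOC)c1C(=O)Cl | intermediate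
12 | (1R)-1-[(2S,4R)-2-tert-butyl-4-methyl-5-oxo-1,3-dioxolan-4-yl]-3,3-diethoxypropyl 2,4-bis(methoxymethoxy)-6-methylbenzoate | C[C@]1([C@H](OC(=O)c2c(C)cc(OCOC)cc2OCOC)CC(OCC)OCC)O[C@H](C(C)(C)C)OC1=O | intermediate
13 | 1,4-bis(trimethylsilyl)buta-1,3-diyne | C[Si](C)(C)C#CC#C[Si](C)(C)C | starting material
14 | lithium 4-(trimethylsilyl)buta-1,3-diyn-1-ide (not isolated) | C[Si](C)(C)C#CC#[C-].[Li+] | intermediate
15 | 5-(trimethylsilyl)penta-2,4-diynal | C[Si](C)(C)C#CC#CC=O | intermediate
16 | tert-butyl 2-(diethoxyphosphoryl)acetate | CCOP(=O)(CC(=O)OC(C)(C)C)OCC | starting material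
17 | sodium salt (α-carbanion) of 16 (not isolated) | CCOP(=O)(OCC)[CH-]C(=O)OC(C)(C)C.[Na+] | intermediate
18 | tert-butyl (2E)-7-(trimethylsilyl)hept-2-ene-4,6-diynoate | C[Si](C)(C)C#CC#C/C=C/C(=O)OC(C)(C)C | intermediate
19 | tert-butyl (2E)-hept-2-ene-4,6-diynoate | C#CC#C/C=C/C(=O)OC(C)(C)C | intermediate
20 | lithium acetylide of 19 (not isolated) | [Li+].[C-]#CC#C/C=C/C(=O)OC(C)(C)C | intermediate
21 | lithium 4-alkynyl-1,3-dioxolan-4-olate from 20 + 12, C6 configuration undefined (not isolated) | C[C@]1([C@H](OC(=O)c2c(C)cc(OCOC)cc2OCOC)CC(OCC)OCC)O[C@H](C(C)(C)C)OC1([O-])C#CC#C/C=C/C(=O)OC(C)(C)C.[Li+] | intermediate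
22 | tert-butyl (2E,9R,10R)-10-{[2,4-bis(methoxymethoxy)-6-methylbenzoyl]oxy}-12,12-diethoxy-9-hydroxy-9-methyl-8-oxododec-2-ene-4,6-diynoate | Cc1cc(OCOC)cc(OCOC)c1C(=O)O[C@H](CC(OCC)OCC)[C@@](C)(O)C(=O)C#CC#C/C=C/C(=O)OC(C)(C)C | intermediate
23 | 7-O-triethylsilyl derivative of 22 in which one C1 ethoxy group is replaced by N-(2,4,6-trimethylpyridinium), triflate salt, C1 undefined (not isolated) | Cc1cc(OCOC)cc(OCOC)c1C(=O)O[C@H](CC(OCC)[n+]1c(C)cc(C)cc1C)[C@@](C)(O[Si](CC)(CC)CC)C(=O)C#CC#C/C=C/C(=O)OC(C)(C)C.[O-]S(=O)(=O)C(F)(F)F | intermediate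
24 | tert-butyl (2E,9R,10R)-10-{[2,4-bis(methoxymethoxy)-6-methylbenzoyl]oxy}-9-methyl-8,12-dioxo-9-[(triethylsilyl)oxy]dodec-2-ene-4,6-diynoate | Cc1cc(OCOC)cc(OCOC)c1C(=O)O[C@H](CC=O)[C@@](C)(O[Si](CC)(CC)CC)C(=O)C#CC#C/C=C/C(=O)OC(C)(C)C | intermediate
25 | monocyclic 3-alkynyl-4-formylcyclohex-2-enone (C8a–C4a bond made; 7R,8R; C8a epimers) (not isolated) | Cc1cc(OCOC)cc(OCOC)c1C(=O)O[C@@H]1C(C=O)C(C#C/C=C/C(=O)OC(C)(C)C)=CC(=O)[C@]1(C)O[Si](CC)(CC)CC | intermediate
26 | (E)-hydroxymethylene dienone tautomer of 25, OH cis to C4a (not isolated) | Cc1cc(OCOC)cc(OCOC)c1C(=O)O[C@@H]1/C(=C/O)C(C#C/C=C/C(=O)OC(C)(C)C)=CC(=O)[C@]1(C)O[Si](CC)(CC)CC | intermediate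
27 | tert-butyl (2E)-3-[(7R,8R)-8-{[2,4-bis(methoxymethoxy)-6-methylbenzoyl]oxy}-7-methyl-6-oxo-7-[(triethylsilyl)oxy]-7,8-dihydro-6H-isochromen-3-yl]prop-2-enoate | Cc1cc(OCOC)cc(OCOC)c1C(=O)O[C@@H]1C2=COC(/C=C/C(=O)OC(C)(C)C)=CC2=CC(=O)[C@]1(C)O[Si](CC)(CC)CC | intermediate
28 | (+)-(2E)-3-[(7R,8R)-8-[(2,4-dihydroxy-6-methylbenzoyl)oxy]-7-hydroxy-7-methyl-6-oxo-7,8-dihydro-6H-isochromen-3-yl]prop-2-enoic acid | Cc1cc(O)cc(O)c1C(=O)O[C@@H]1C2=COC(/C=C/C(=O)O)=CC2=CC(=O)[C@]1(C)O | target

**Totals**
Total step count: 12.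
Longest linear sequence: 7 steps (1 → 3 → 5 → 9 → 10 → 11 → 12, from L-lactic acid).

**Three steps most likely to fail**

1. Step 11. Enolisation of 24 may be too slow relative to decay of the diynone. The C8 aroyloxy group may be lost from the enol or from 26. A 5-exo closure may also intrude.
The fallback sets out from 7 and comes back at 27. It takes the leaving group out of the cyclisation substrate and acylates last.
   - Silylate 7 (Et3SiCl, imidazole, DMF) to the 8-O-triethylsilyl ether F1.
   - Add acetylide 20 as in step 9 to obtain the hydroxy diynone F2.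
   - Treat this with Et3SiOSO2CF3/2,4,6-trimethylpyridine and then water, as in step 10, to get the bis(triethylsilyloxy) aldehyde F3.
   - Close both rings by an anionic double conjugate addition (Cs2CO3, MeCN, 0 °C). A silyloxide is a poor E1cB leaving group, so a true enolate can now be used. This gives the bicyclic bis(silyl ether) F4.
   - Pyridinium p-toluenesulfonate in MeOH at 0 °C frees only the secondary allylic alcohol F5.
   - Acylate F5 with acid chloride 11 (Et3N, 4-(dimethylamino)pyridine) to give 27.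

2. Step 9. The stabilised, ester-bearing acetylide 20 may be too sluggish toward the hindered dioxolanone carbonyl, or may oligomerise on warming.
The fallback sets out from 12 and comes back at 22. It changes the electrophile to the aldehyde oxidation level.
   - (Me2CHCH2)2AlH in CH2Cl2 at −78 °C reduces only the dioxolanone carbonyl to the lactol F6.
   - Two equivalents of 20 open it, with loss of pivalaldehyde, and add to the unmasked aldehyde to give the propargylic diol F7. The C6 epimers are of no consequence.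
   - MnO2 in CH2Cl2 oxidises the propargylic carbinol selectively to 22.

3. Step 3. The exocyclic carbinol centre C8 is set only by transition-state topicity, so the ratio may be low or even reversed.
The fallback sets out from 7, used as the crude mixture, and comes back at 7 as a single isomer. C8 is then set by reagent control instead of aldol topicity.
   - The mixture of 7 with the unwanted (8S)-epimer F8 is oxidised (Dess–Martin periodinane, NaHCO3, CH2Cl2) to the β-keto dioxolanone F9.
   - F9 is reduced with BH3·SMe2 and (S)-1-methyl-3,3-diphenyltetrahydro-1H,3H-pyrrolo[1,2-c][1,3,2]oxazaborole (10 mol %). The quaternary C7 is the large group and the CH2 is the small group, which gives the (8R)-alcohol 7.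

**Further compounds**
F1 | step 11 | (2S,5R)-2-tert-butyl-5-[(1R)-3,3-diethoxy-1-(triethylsilyloxy)propyl]-5-methyl-1,3-dioxolan-4-one | C[C@]1([C@H](O[Si](CC)(CC)CC)CC(OCC)OCC)O[C@H](C(C)(C)C)OC1=O
F2 | step 11 | tert-butyl (2E,9R,10R)-12,12-diethoxy-9-hydroxy-9-methyl-8-oxo-10-(triethylsilyloxy)dodec-2-ene-4,6-diynoate | CC[Si](CC)(CC)O[C@H](CC(OCC)OCC)[C@@](C)(O)C(=O)C#CC#C/C=C/C(=O)OC(C)(C)C
F3 | step 11 | tert-butyl (2E,9R,10R)-9-methyl-8,12-dioxo-9,10-bis(triethylsilyloxy)dodec-2-ene-4,6-diynoate | CC[Si](CC)(CC)O[C@H](CC=O)[C@@](C)(O[Si](CC)(CC)CC)C(=O)C#CC#C/C=C/C(=O)OC(C)(C)C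
F4 | step 11 | tert-butyl (2E)-3-[(7R,8R)-7-methyl-6-oxo-7,8-bis(triethylsilyloxy)-7,8-dihydro-6H-isochromen-3-yl]prop-2-enoate | CC[Si](CC)(CC)O[C@@H]1C2=COC(/C=C/C(=O)OC(C)(C)C)=CC2=CC(=O)[C@]1(C)O[Si](CC)(CC)CC
F5 | step 11 | tert-butyl (2E)-3-[(7R,8R)-8-hydroxy-7-methyl-6-oxo-7-(triethylsilyloxy)-7,8-dihydro-6H-isochromen-3-yl]prop-2-enoate | O[C@@H]1C2=COC(/C=C/C(=O)OC(C)(C)C)=CC2=CC(=O)[C@]1(C)O[Si](CC)(CC)CC
F6 | step 9 | lactol of 12 (dioxolanone C=O reduced to CH–OH, anomers) | C[C@]1([C@H](OC(=O)c2c(C)cc(OCOC)cc2OCOC)CC(OCC)OCC)O[C@H](C(C)(C)C)OC1O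
F7 | step 9 | 8-hydroxy analogue of 22 (C6 carbinol epimers; propargylic diol) | Cc1cc(OCOC)cc(OCOC)c1C(=O)O[C@H](CC(OCC)OCC)[C@@](C)(O)C(O)C#CC#C/C=C/C(=O)OC(C)(C)C
F8 | step 3 | (2S,5R)-2-tert-butyl-5-[(1S)-3,3-diethoxy-1-hydroxypropyl]-5-methyl-1,3-dioxolan-4-one | C[C@]1([C@@H](O)CC(OCC)OCC)O[C@H](C(C)(C)C)OC1=O
F9 | step 3 | (2S,5R)-2-tert-butyl-5-(3,3-diethoxypropanoyl)-5-methyl-1,3-dioxolan-4-one | C[C@]1(C(=O)CC(OCC)OCC)O[C@H](C(C)(C)C)OC1=O
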